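## Retrosynthetic overview

1. The (2Z)-4-acetoxy-2-methylbut-2-enoate on the C3 oxygen and the acrylic acid (carried as a PMB-protected 2-substituted allyl alcohol) are installed last. The ethenyl group and the CH2OH of the hydroxypropenyl group are released together from one lactone (i-Bu2AlH, then Ph3P=CH2).
2. Key disconnection: the ring bond between the carbinol carbon C1 and C6 (the CH that carries the hydroxypropenyl group), made by an intramolecular carbonyl-ene reaction of an aldehyde tethered to a 3,6-dihydro-2H-pyran-2-one.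
3. Enabling feature: on the cyclohexane the ethenyl carbon on quaternary C5 and the CH2O of the C6 side chain are cis. Both fit into one six-membered lactone (C=O = future ethenyl CH, OCH2 = future CH2OH) whose ring C=C carries the methyl that becomes the exocyclic =CH2, so HO–C1–C6–C(=CH2) is the ene retron.
4. The aldehyde comes from an auxiliary-controlled syn-aldol (C2, C3) on a lactone aldehyde whose quaternary centre (C5) is relayed from (R)-lactate by a Claisen rearrangement.
5. Ring order: dihydropyranone by ring-closing metathesis, then the cyclohexane by the ene reaction, then opening of the lactone.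

Key step: step 14

Remarks: Ring locants used for the cyclohexanes 26–28 and 33–37 are C1 = carbinol carbon made in step 14, C2 = CH carrying the three-carbon unit that becomes the acrylic acid, C3 = CH–O that is esterified, C4 = CH2, C5 = quaternary carbon, C6 = CH carrying the hydroxypropenyl unit. Assumption: the butenoate is Z as the SMILES encodes (CH2OAc cis to the ester carbonyl). The acetal centre in 7–9 and the lactol centre in 25 are inconsequential epimer mixtures.

## Route

Step 1
Reactants: 1 2-methylprop-2-en-1-ol; 2 2-bromopropanoyl bromide (racemic)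
Product: 3 2-methylprop-2-en-1-yl 2-bromopropanoate (racemic)
Conditions: pyridine, CH2Cl2, 0 °C → rt
Reagents that add atoms: none
Why: Acylation of the primary allylic alcohol by the acid bromide with pyridine as HBr scavenger (esterification); the racemic α-bromo centre disappears in step 2.

Step 2
Reactants: 3 2-methylprop-2-en-1-yl 2-bromopropanoate
Product: 5 2-methylprop-2-en-1-yl 2-(triphenyl-λ5-phosphanylidene)propanoate, via phosphonium bromide 4 (not isolated)
Conditions: PPh3, toluene, 80 °C; then aq. NaOH, CH2Cl2, rt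
Reagents that add atoms: triphenylphosphine, c1ccc(cc1)P(c1ccccc1)c1ccccc1
Why: SN2 quaternisation of PPh3 by the α-bromo ester and deprotonation of the salt give the ester-stabilised ylide, the standard preparation of Wittig reagents of this type.

Step 3
Reactants: 6 methyl (2R)-2-hydroxypropanoate (methyl (R)-lactate)
Product: 7 methyl (2R)-2-(1-ethoxyethoxy)propanoate
Conditions: ethyl vinyl ether, PPTS (cat.), CH2Cl2, rt
Reagents that add atoms: ethyl vinyl ether, C=COCC
Why: Acid-catalysed addition of the hydroxyl group to the enol ether gives the mixed acetal without touching the lactate stereocentre, and this acetal is the later source of the vinyl ether.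

Step 4
Reactants: 7 methyl (2R)-2-(1-ethoxyethoxy)propanoate; 5 2-methylprop-2-en-1-yl 2-(triphenyl-λ5-phosphanylidene)propanoate
Product: 9 2-methylprop-2-en-1-yl (2E,4R)-4-(1-ethoxyethoxy)-2-methylpent-2-enoate, via aldehyde 8 (not isolated)
Conditions: i-Bu2AlH (1.05 equiv), CH2Cl2, −78 °C; then 5, −78 °C → rt
Reagents that add atoms: none
Why: Half-reduction of the ester to the aluminium hemiacetal and Wittig olefination of the aldehyde as it is released avoid handling the racemisation-prone α-alkoxy aldehyde, and the stabilised α-branched ylide should give the (E)-trisubstituted enoate.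

Step 5
Reactants: 9 2-methylprop-2-en-1-yl (2E,4R)-4-(1-ethoxyethoxy)-2-methylpent-2-enoate
Product: 10 2-methylprop-2-en-1-yl (2E,4R)-4-(ethenyloxy)-2-methylpent-2-enoate
Conditions: TMSOTf, Et3N, CH2Cl2, 0 °C → rt
Reagents that add atoms: none
Why: The silyl triflate ionises the mixed acetal at the less hindered ethoxy oxygen and triethylamine deprotonates the oxocarbenium ion (Gassman-type acetal-to-enol-ether elimination), which should give the allyl vinyl ether.

Step 6
Reactants: 10 2-methylprop-2-en-1-yl (2E,4R)-4-(ethenyloxy)-2-methylpent-2-enoate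
Product: 11 2-methylprop-2-en-1-yl (2R,3E)-2-methyl-2-(2-oxoethyl)pent-3-enoate
Conditions: toluene (trace Et3N), 140 °C, sealed tube
Reagents that add atoms: none
Why: Claisen rearrangement through a chair transition state with the carbinol methyl equatorial transfers the (R) C–O centre to the new quaternary carbon (1,3-chirality transfer) and leaves an (E)-propenyl group; the minor (Z)-propenyl product carries the opposite quaternary centre and is expected to be removed as a diastereomer after step 11.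

Step 7
Reactants: 11 2-methylprop-2-en-1-yl (2R,3E)-2-methyl-2-(2-oxoethyl)pent-3-enoate
Product: 12 2-[(3R)-3,5-dimethyl-2-oxo-3,6-dihydro-2H-pyran-3-yl]acetaldehyde
Conditions: second-generation Grubbs catalyst (H2IMes)(PCy3)Cl2Ru=CHPh (5 mol %), toluene (0.005 M), 80 °C
Reagents that add atoms: none
Why: Ring-closing metathesis between the methallyl alkene and the propenyl group forms the trisubstituted ring alkene of the six-membered lactone with loss of propene; the α-quaternary centre favours closure and no other alkene is present at this stage.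

Step 8
Reactants: 13 3-chloro-2-(chloromethyl)prop-1-ene; 14 (4-methoxyphenyl)methanol
Product: 15 1-({[2-(chloromethyl)prop-2-en-1-yl]oxy}methyl)-4-methoxybenzene
Conditions: NaH, THF/DMF, 0 °C → rt (13 in excess)
Reagents that add atoms: none
Why: Williamson etherification of the alkoxide with one of two equivalent allylic chlorides, with excess dichloride suppressing the bis-ether.

Step 9
Reactants: 15 1-({[2-(chloromethyl)prop-2-en-1-yl]oxy}methyl)-4-methoxybenzene
Product: 17 3-{[(4-methoxyphenyl)methoxy]methyl}but-3-enoic acid, via allylmagnesium chloride 16 (not isolated)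
Conditions: Mg, THF, 0 °C; then CO2, −40 °C → rt; aq. HCl
Reagents that add atoms: carbon dioxide, O=C=O
Why: Magnesium insertion into the allylic chloride and carboxylation of the symmetrical 2-substituted allyl Grignard reagent should give the β,γ-unsaturated acid (Grignard carboxylation).

Step 10
Reactants: 17 3-{[(4-methoxyphenyl)methoxy]methyl}but-3-enoic acid; 18 (4R)-4-benzyl-1,3-thiazolidine-2-thione
Product: 19 1-[(4R)-4-benzyl-2-sulfanylidene-1,3-thiazolidin-3-yl]-3-{[(4-methoxyphenyl)methoxy]methyl}but-3-en-1-one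
Conditions: EDC·HCl, DMAP (cat.), CH2Cl2, 0 °C
Reagents that add atoms: none
Why: Carbodiimide-mediated N-acylation of the thiazolidinethione, run cold with little DMAP so that the β,γ-alkene is not moved into conjugation.

Step 11
Reactants: 19 1-[(4R)-4-benzyl-2-sulfanylidene-1,3-thiazolidin-3-yl]-3-{[(4-methoxyphenyl)methoxy]methyl}but-3-en-1-one; 12 2-[(3R)-3,5-dimethyl-2-oxo-3,6-dihydro-2H-pyran-3-yl]acetaldehyde
Product: 21 (2R,3S)-1-[(4R)-4-benzyl-2-sulfanylidene-1,3-thiazolidin-3-yl]-4-[(3R)-3,5-dimethyl-2-oxo-3,6-dihydro-2H-pyran-3-yl]-3-hydroxy-2-{3-[(4-methoxyphenyl)methoxy]prop-1-en-2-yl}butan-1-one, via chlorotitanium enolate 20 (not isolated)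
Conditions: TiCl4 (1.05 equiv), i-Pr2NEt (1.1 equiv), NMP (1.0 equiv), CH2Cl2, 0 °C; then 12, −78 → 0 °C
Reagents that add atoms: none
Why: Soft enolisation gives the (Z)-chlorotitanium enolate, which adds through its α-carbon to the aldehyde in a Zimmerman–Traxler chair on the face opposite the benzyl group (Crimmins "Evans-syn" aldol), setting both new centres (2R,3S) under auxiliary control irrespective of the remote quaternary centre.

Step 12
Reactants: 21 the syn-aldol adduct
Product: 22 (2R,3S)-1-[(4R)-4-benzyl-2-sulfanylidene-1,3-thiazolidin-3-yl]-4-[(3R)-3,5-dimethyl-2-oxo-3,6-dihydro-2H-pyran-3-yl]-2-{3-[(4-methoxyphenyl)methoxy]prop-1-en-2-yl}-3-[(triethylsilyl)oxy]butan-1-one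
Conditions: TESOTf, 2,6-lutidine, CH2Cl2, −78 → 0 °C
Reagents that add atoms: triethylsilyl trifluoromethanesulfonate, CC[Si](CC)(CC)OS(=O)(=O)C(F)(F)F
Why: Silylation of the secondary aldol hydroxyl with a silyl triflate and a hindered base blocks retro-aldol and β-elimination in the next steps.

Step 13
Reactants: 22 the TES-protected aldol adduct
Product: 23 (2R,3S)-4-[(3R)-3,5-dimethyl-2-oxo-3,6-dihydro-2H-pyran-3-yl]-2-{3-[(4-methoxyphenyl)methoxy]prop-1-en-2-yl}-3-[(triethylsilyl)oxy]butanal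
Conditions: i-Bu2AlH (1.2 equiv), CH2Cl2, −78 °C, short reaction time
Reagents that add atoms: none
Why: The N-acylthiazolidinethione is far more electrophilic than the hindered α-quaternary lactone and should be reduced at −78 °C to a stable tetrahedral aluminium adduct that releases the aldehyde on work-up (direct reductive removal of the Crimmins auxiliary).

Step 14
Reactants: 23 (2R,3S)-4-[(3R)-3,5-dimethyl-2-oxo-3,6-dihydro-2H-pyran-3-yl]-2-{3-[(4-methoxyphenyl)methoxy]prop-1-en-2-yl}-3-[(triethylsilyl)oxy]butanal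
Product: 24 (4aR,5R,6S,7S,8aR)-5-hydroxy-6-{3-[(4-methoxyphenyl)methoxy]prop-1-en-2-yl}-8a-methyl-4-methylidene-7-[(triethylsilyl)oxy]octahydro-1H-isochromen-1-one (cis-fused)
Conditions: Me2AlCl (1.5 equiv), CH2Cl2, −78 → −30 °C
Reagents that add atoms: none
Why: Me2AlCl binds the aldehyde oxygen and the ring alkene of the dihydropyranone adds through its CH carbon to the carbonyl carbon while a hydrogen of the ring methyl shifts to oxygen in a concerted, asynchronous six-centre ene process, after which the aluminium alkoxide loses methane and so removes the proton source. The closest known reaction is the Lewis-acid-promoted intramolecular carbonyl-ene cyclization of citronellal to isopulegol, here applied to an endocyclic trisubstituted alkene. The cyclohexane closes in a 6-exo mode with respect to both the C=O and the C=C unit and is cis-fused to the lactone. The ring-fusion CH is set by the lactone tether, because the aldehyde chain hangs from the quaternary carbon and can only reach the alkene face on which it sits, so the fusion hydrogen ends cis to the angular methyl. The carbinol centre is set by the conformation of the closing ring in which the OTES and alkoxypropenyl groups (both fixed by the aldol) are equatorial, the chain sits pseudo-axial on the lactone ring and the methyl-bearing alkene carbon ends axial on the new ring, since the other chair would hold OTES 1,3-diaxial to the lactone carbonyl carbon; there the aluminium-bound oxygen is equatorial, anti to the C5–C6 bond, which places the hydroxyl cis to the carbon branch on C6 and trans to the alkoxypropenyl group. The step needs hydrogen transfer from the ring methyl and not from the ring OCH2, which is secured because an oxygen anti to the C5–C6 bond lies on the side of the alkene hydrogen, over the methyl (the alkene substituent trans to the quaternary carbon), and far from the OCH2.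

Step 15
Reactants: 24 the cis-fused bicyclic lactone
Product: 25 (4aR,5R,6S,7S,8aR)-6-{3-[(4-methoxyphenyl)methoxy]prop-1-en-2-yl}-8a-methyl-4-methylidene-7-[(triethylsilyl)oxy]octahydro-1H-isochromene-1,5-diol (lactol, both C1 epimers)
Conditions: i-Bu2AlH (3 equiv), CH2Cl2, −78 °C
Reagents that add atoms: none
Why: Lactone half-reduction, in which the aluminium lactolate is stable at −78 °C and gives the lactol on work-up while silyl and PMB ethers are inert (one equivalent is consumed by the free hydroxyl).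

Step 16
Reactants: 25 the lactol
Product: 26 (1R,2S,3S,5S,6S)-5-ethenyl-6-(3-hydroxyprop-1-en-2-yl)-2-{3-[(4-methoxyphenyl)methoxy]prop-1-en-2-yl}-5-methyl-3-[(triethylsilyl)oxy]cyclohexan-1-ol
Conditions: Ph3PCH3Br, KOtBu, THF, 0 °C → rt
Reagents that add atoms: methyltriphenylphosphonium bromide, C[P+](c1ccccc1)(c1ccccc1)c1ccccc1.[Br-]
Why: The lactol opens under base to a neopentyl hydroxy aldehyde that cannot enolise and undergoes Wittig methylenation, which should deliver the ethenyl group and the free allylic CH2OH in one operation.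

Step 17
Reactants: 26 the diol
Product: 27 (1R,2R,3S,5S,6S)-1-[(tert-butyldimethylsilyl)oxy]-6-{3-[(tert-butyldimethylsilyl)oxy]prop-1-en-2-yl}-5-ethenyl-2-{3-[(4-methoxyphenyl)methoxy]prop-1-en-2-yl}-5-methyl-3-[(triethylsilyl)oxy]cyclohexane
Conditions: TBSOTf (3 equiv), 2,6-lutidine, CH2Cl2, −78 → 0 °C
Reagents that add atoms: tert-butyldimethylsilyl trifluoromethanesulfonate, CC(C)(C)[Si](C)(C)OS(=O)(=O)C(F)(F)F
Why: The silyl triflate silylates both the primary allylic and the hindered secondary hydroxyl, while the triethylsilyl ether stays in place.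

Step 18
Reactants: 27 the tris-silyl ether
Product: 28 (1R,2R,3S,5S,6S)-1-[(tert-butyldimethylsilyl)oxy]-6-{3-[(tert-butyldimethylsilyl)oxy]prop-1-en-2-yl}-5-ethenyl-2-{3-[(4-methoxyphenyl)methoxy]prop-1-en-2-yl}-5-methylcyclohexan-3-ol
Conditions: PPTS (cat.), MeOH/CH2Cl2, 0 °C
Reagents that add atoms: none
Why: Acid-catalysed methanolysis removes the triethylsilyl ether, which is about two orders of magnitude more acid-labile than the two tert-butyldimethylsilyl ethers, and should free only the hydroxyl that is to be esterified.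

Step 19
Reactants: 29 3-methylfuran-2(5H)-one
Product: 31 (2Z)-4-(acetyloxy)-2-methylbut-2-enoic acid, via sodium carboxylate 30 (not isolated)
Conditions: NaOH (1 equiv), H2O/THF, rt; evaporate; Ac2O, pyridine, DMAP (cat.), 0 °C → rt; aq. work-up at pH 3
Reagents that add atoms: sodium hydroxide, [Na+].[OH-]; acetic anhydride, CC(=O)OC(C)=O
Why: Saponification of the butenolide fixes the Z geometry (CH2O cis to the carboxylate) and acetylation of the hydroxy carboxylate before acidification prevents relactonisation, the mixed acetic anhydride being hydrolysed on work-up.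

Step 20
Reactants: 28 the C3 alcohol; 31 (2Z)-4-(acetyloxy)-2-methylbut-2-enoic acid
Product: 33 (1R,2R,3S,5S,6S)-1-[(tert-butyldimethylsilyl)oxy]-6-{3-[(tert-butyldimethylsilyl)oxy]prop-1-en-2-yl}-5-ethenyl-2-{3-[(4-methoxyphenyl)methoxy]prop-1-en-2-yl}-5-methylcyclohexan-3-yl (2Z)-4-(acetyloxy)-2-methylbut-2-enoate, via mixed anhydride 32 (not isolated)
Conditions: 2,4,6-Cl3C6H2COCl, Et3N, toluene, rt; then 28, DMAP, rt
Reagents that add atoms: none
Why: Yamaguchi esterification through the preformed mixed anhydride acylates the secondary alcohol under mild conditions of the kind used to preserve angelate-type (Z) geometry.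

Step 21
Reactants: 33 the PMB-protected ester
Product: 34 (1R,2R,3S,5S,6S)-1-[(tert-butyldimethylsilyl)oxy]-6-{3-[(tert-butyldimethylsilyl)oxy]prop-1-en-2-yl}-5-ethenyl-2-(3-hydroxyprop-1-en-2-yl)-5-methylcyclohexan-3-yl (2Z)-4-(acetyloxy)-2-methylbut-2-enoate
Conditions: DDQ, CH2Cl2/pH 7 buffer, 0 °C
Reagents that add atoms: none
Why: Oxidative cleavage of the p-methoxybenzyl ether by DDQ under buffered conditions should leave silyl ethers, esters and alkenes untouched.

Step 22
Reactants: 34 the allylic alcohol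
Product: 36 2-[(1R,2R,3S,5S,6S)-3-{[(2Z)-4-(acetyloxy)-2-methylbut-2-enoyl]oxy}-1-[(tert-butyldimethylsilyl)oxy]-6-{3-[(tert-butyldimethylsilyl)oxy]prop-1-en-2-yl}-5-ethenyl-5-methylcyclohexan-2-yl]prop-2-enoic acid, via enal 35 (not isolated)
Conditions: Dess–Martin periodinane, NaHCO3, CH2Cl2, 0 °C; then NaClO2, NaH2PO4, 2-methylbut-2-ene, t-BuOH/H2O, 0 °C → rt
Reagents that add atoms: sodium chlorite, [Na+].[O-]Cl=O
Why: Dess–Martin oxidation of the primary allylic alcohol gives the 2-substituted acrolein, which Pinnick oxidation with a hypochlorite scavenger converts into the acrylic acid, while the silyl ether on the neighbouring carbinol prevents lactol and lactone formation.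

Step 23
Reactants: 36 the bis-silylated acid
Product: 37 2-[(1R,2S,3S,5S,6S)-3-{[(2Z)-4-(acetyloxy)-2-methylbut-2-enoyl]oxy}-5-ethenyl-1-hydroxy-6-(3-hydroxyprop-1-en-2-yl)-5-methylcyclohexan-2-yl]prop-2-enoic acid (target, CNP0261293.8)
Conditions: HF·pyridine, pyridine, THF, 0 °C → rt
Reagents that add atoms: none
Why: Buffered fluoride should cleave both silyl ethers under weakly acidic conditions that leave the acetate, the enoate ester and the free acid intact.

## Compound list

1 | 2-methylprop-2-en-1-ol | C=C(C)CO | starting material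
2 | 2-bromopropanoyl bromide (racemic) | CC(Br)C(Br)=O | starting material
3 | 2-methylprop-2-en-1-yl 2-bromopropanoate (racemic) | CC(Br)C(=O)OCC(C)=C | intermediate
4 | {1-[(2-methylprop-2-en-1-yl)oxy]-1-oxopropan-2-yl}triphenylphosphonium bromide | CC(C(=O)OCC(C)=C)[P+](c1ccccc1)(c1ccccc1)c1ccccc1.[Br-] | intermediate
5 | 2-methylprop-2-en-1-yl 2-(triphenyl-λ5-phosphanylidene)propanoate | CC(C(=O)OCC(C)=C)=P(c1ccccc1)(c1ccccc1)c1ccccc1 | intermediate
6 | methyl (2R)-2-hydroxypropanoate | C[C@@H](O)C(=O)OC | starting material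
7 | methyl (2R)-2-(1-ethoxyethoxy)propanoate | C[C@@H](OC(C)OCC)C(=O)OC | intermediate
8 | (2R)-2-(1-ethoxyethoxy)propanal | C[C@@H](OC(C)OCC)C=O | intermediate
9 | 2-methylprop-2-en-1-yl (2E,4R)-4-(1-ethoxyethoxy)-2-methylpent-2-enoate | C[C@@H](OC(C)OCC)/C=C(\C)C(=O)OCC(C)=C | intermediate
10 | 2-methylprop-2-en-1-yl (2E,4R)-4-(ethenyloxy)-2-methylpent-2-enoate | C[C@@H](OC=C)/C=C(\C)C(=O)OCC(C)=C | intermediate
11 | 2-methylprop-2-en-1-yl (2R,3E)-2-methyl-2-(2-oxoethyl)pent-3-enoate | O=CC[C@](C)(/C=C/C)C(=O)OCC(C)=C | intermediate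
12 | 2-[(3R)-3,5-dimethyl-2-oxo-3,6-dihydro-2H-pyran-3-yl]acetaldehyde | O=C1OCC(C)=C[C@@]1(C)CC=O | intermediate
13 | 3-chloro-2-(chloromethyl)prop-1-ene | C=C(CCl)CCl | starting material
14 | (4-methoxyphenyl)methanol | COc1ccc(CO)cc1 | starting material
15 | 1-({[2-(chloromethyl)prop-2-en-1-yl]oxy}methyl)-4-methoxybenzene | C=C(CCl)COCc1ccc(OC)cc1 | intermediate
16 | (2-{[(4-methoxyphenyl)methoxy]methyl}prop-2-en-1-yl)magnesium chloride | C=C(C[Mg]Cl)COCc1ccc(OC)cc1 | intermediate
17 | 3-{[(4-methoxyphenyl)methoxy]methyl}but-3-enoic acid | C=C(COCc1ccc(OC)cc1)CC(=O)O | intermediate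
18 | (4R)-4-benzyl-1,3-thiazolidine-2-thione | S=C1N[C@H](Cc2ccccc2)CS1 | starting material
19 | 1-[(4R)-4-benzyl-2-sulfanylidene-1,3-thiazolidin-3-yl]-3-{[(4-methoxyphenyl)methoxy]methyl}but-3-en-1-one | C=C(COCc1ccc(OC)cc1)CC(=O)N1C(=S)SC[C@H]1Cc1ccccc1 | intermediate
20 | trichlorotitanium (Z)-enolate of 19 | Cl[Ti](Cl)(Cl)O/C(=C\C(=C)COCc1ccc(OC)cc1)N1C(=S)SC[C@H]1Cc1ccccc1 | intermediate
21 | (2R,3S)-1-[(4R)-4-benzyl-2-sulfanylidene-1,3-thiazolidin-3-yl]-4-[(3R)-3,5-dimethyl-2-oxo-3,6-dihydro-2H-pyran-3-yl]-3-hydroxy-2-{3-[(4-methoxyphenyl)methoxy]prop-1-en-2-yl}butan-1-one | O=C1OCC(C)=C[C@@]1(C)C[C@H](O)[C@@H](C(=C)COCc2ccc(OC)cc2)C(=O)N3C(=S)SC[C@H]3Cc4ccccc4 | intermediate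
22 | (2R,3S)-1-[(4R)-4-benzyl-2-sulfanylidene-1,3-thiazolidin-3-yl]-4-[(3R)-3,5-dimethyl-2-oxo-3,6-dihydro-2H-pyran-3-yl]-2-{3-[(4-methoxyphenyl)methoxy]prop-1-en-2-yl}-3-[(triethylsilyl)oxy]butan-1-one | O=C1OCC(C)=C[C@@]1(C)C[C@H](O[Si](CC)(CC)CC)[C@@H](C(=C)COCc2ccc(OC)cc2)C(=O)N3C(=S)SC[C@H]3Cc4ccccc4 | intermediate
23 | (2R,3S)-4-[(3R)-3,5-dimethyl-2-oxo-3,6-dihydro-2H-pyran-3-yl]-2-{3-[(4-methoxyphenyl)methoxy]prop-1-en-2-yl}-3-[(triethylsilyl)oxy]butanal | O=C1OCC(C)=C[C@@]1(C)C[C@H](O[Si](CC)(CC)CC)[C@@H](C(=C)COCc2ccc(OC)cc2)C=O | intermediate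
24 | (4aR,5R,6S,7S,8aR)-5-hydroxy-6-{3-[(4-methoxyphenyl)methoxy]prop-1-en-2-yl}-8a-methyl-4-methylidene-7-[(triethylsilyl)oxy]octahydro-1H-isochromen-1-one | O=C2[C@]1(C)C[C@H](O[Si](CC)(CC)CC)[C@@H](C(=C)COCc3ccc(OC)cc3)[C@H](O)[C@@H]1C(=C)CO2 | intermediate
25 | (4aR,5R,6S,7S,8aR)-6-{3-[(4-methoxyphenyl)methoxy]prop-1-en-2-yl}-8a-methyl-4-methylidene-7-[(triethylsilyl)oxy]octahydro-1H-isochromene-1,5-diol (C1 epimers) | OC2[C@]1(C)C[C@H](O[Si](CC)(CC)CC)[C@@H](C(=C)COCc3ccc(OC)cc3)[C@H](O)[C@@H]1C(=C)CO2 | intermediate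
26 | (1R,2S,3S,5S,6S)-5-ethenyl-6-(3-hydroxyprop-1-en-2-yl)-2-{3-[(4-methoxyphenyl)methoxy]prop-1-en-2-yl}-5-methyl-3-[(triethylsilyl)oxy]cyclohexan-1-ol | C=C[C@]1(C)C[C@H](O[Si](CC)(CC)CC)[C@@H](C(=C)COCc2ccc(OC)cc2)[C@H](O)[C@@H]1C(=C)CO | intermediate
27 | (1R,2R,3S,5S,6S)-1-[(tert-butyldimethylsilyl)oxy]-6-{3-[(tert-butyldimethylsilyl)oxy]prop-1-en-2-yl}-5-ethenyl-2-{3-[(4-methoxyphenyl)methoxy]prop-1-en-2-yl}-5-methyl-3-[(triethylsilyl)oxy]cyclohexane | C=C[C@]1(C)C[C@H](O[Si](CC)(CC)CC)[C@@H](C(=C)COCc2ccc(OC)cc2)[C@H](O[Si](C)(C)C(C)(C)C)[C@@H]1C(=C)CO[Si](C)(C)C(C)(C)C | intermediate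
28 | (1R,2R,3S,5S,6S)-1-[(tert-butyldimethylsilyl)oxy]-6-{3-[(tert-butyldimethylsilyl)oxy]prop-1-en-2-yl}-5-ethenyl-2-{3-[(4-methoxyphenyl)methoxy]prop-1-en-2-yl}-5-methylcyclohexan-3-ol | C=C[C@]1(C)C[C@H](O)[C@@H](C(=C)COCc2ccc(OC)cc2)[C@H](O[Si](C)(C)C(C)(C)C)[C@@H]1C(=C)CO[Si](C)(C)C(C)(C)C | intermediate
29 | 3-methylfuran-2(5H)-one | CC1=CCOC1=O | starting material
30 | sodium (2Z)-4-hydroxy-2-methylbut-2-enoate | OC/C=C(/C)C(=O)[O-].[Na+] | intermediate
31 | (2Z)-4-(acetyloxy)-2-methylbut-2-enoic acid | CC(=O)OC/C=C(/C)C(=O)O | intermediate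
32 | (2Z)-4-(acetyloxy)-2-methylbut-2-enoic 2,4,6-trichlorobenzoic anhydride | CC(=O)OC/C=C(/C)C(=O)OC(=O)c1c(Cl)cc(Cl)cc1Cl | intermediate
33 | (1R,2R,3S,5S,6S)-1-[(tert-butyldimethylsilyl)oxy]-6-{3-[(tert-butyldimethylsilyl)oxy]prop-1-en-2-yl}-5-ethenyl-2-{3-[(4-methoxyphenyl)methoxy]prop-1-en-2-yl}-5-methylcyclohexan-3-yl (2Z)-4-(acetyloxy)-2-methylbut-2-enoate | C=C[C@]1(C)C[C@H](OC(=O)/C(C)=C\COC(C)=O)[C@@H](C(=C)COCc2ccc(OC)cc2)[C@H](O[Si](C)(C)C(C)(C)C)[C@@H]1C(=C)CO[Si](C)(C)C(C)(C)C | intermediate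
34 | (1R,2R,3S,5S,6S)-1-[(tert-butyldimethylsilyl)oxy]-6-{3-[(tert-butyldimethylsilyl)oxy]prop-1-en-2-yl}-5-ethenyl-2-(3-hydroxyprop-1-en-2-yl)-5-methylcyclohexan-3-yl (2Z)-4-(acetyloxy)-2-methylbut-2-enoate | C=C[C@]1(C)C[C@H](OC(=O)/C(C)=C\COC(C)=O)[C@@H](C(=C)CO)[C@H](O[Si](C)(C)C(C)(C)C)[C@@H]1C(=C)CO[Si](C)(C)C(C)(C)C | intermediate
35 | (1R,2R,3S,5S,6S)-1-[(tert-butyldimethylsilyl)oxy]-6-{3-[(tert-butyldimethylsilyl)oxy]prop-1-en-2-yl}-5-ethenyl-5-methyl-2-(3-oxoprop-1-en-2-yl)cyclohexan-3-yl (2Z)-4-(acetyloxy)-2-methylbut-2-enoate | C=C[C@]1(C)C[C@H](OC(=O)/C(C)=C\COC(C)=O)[C@@H](C(=C)C=O)[C@H](O[Si](C)(C)C(C)(C)C)[C@@H]1C(=C)CO[Si](C)(C)C(C)(C)C | intermediate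
36 | 2-[(1R,2R,3S,5S,6S)-3-{[(2Z)-4-(acetyloxy)-2-methylbut-2-enoyl]oxy}-1-[(tert-butyldimethylsilyl)oxy]-6-{3-[(tert-butyldimethylsilyl)oxy]prop-1-en-2-yl}-5-ethenyl-5-methylcyclohexan-2-yl]prop-2-enoic acid | C=C[C@]1(C)C[C@H](OC(=O)/C(C)=C\COC(C)=O)[C@@H](C(=C)C(=O)O)[C@H](O[Si](C)(C)C(C)(C)C)[C@@H]1C(=C)CO[Si](C)(C)C(C)(C)C | intermediate
37 | 2-[(1R,2S,3S,5S,6S)-3-{[(2Z)-4-(acetyloxy)-2-methylbut-2-enoyl]oxy}-5-ethenyl-1-hydroxy-6-(3-hydroxyprop-1-en-2-yl)-5-methylcyclohexan-2-yl]prop-2-enoic acid | C=C[C@]1(C)C[C@H](OC(=O)/C(C)=C\COC(C)=O)[C@@H](C(=C)C(=O)O)[C@H](O)[C@@H]1C(=C)CO | target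

## Step count and risks

Total step count: 23. Longest linear sequence: 18 steps (steps 1, 2, 4–7, 11–18 and 20–23; 1 → 3 → 5 → 9 → 10 → 11 → 12 → 21 → 22 → 23 → 24 → 25 → 26 → 27 → 28 → 33 → 34 → 36 → 37).

Steps most likely to fail:

**Step 14 (ene ring closure).** The ring alkene is slowed by the adjacent lactone carbonyl and the allylic ester oxygen. Isomerisation of the β,γ-unsaturated aldehyde into conjugation, methyl transfer from aluminium, or chloride capture of the cationic intermediate may then outrun hydrogen transfer. Closure through the competing chair with the silyloxy group axial would erode the facial selectivity at the aldehyde carbon. An aluminium chelate between the aldehyde oxygen and the silyloxy oxygen would turn the oxygen toward the ring OCH2. The fallback replaces the ene donor by an allylsilane (intramolecular Hosomi–Sakurai addition), which is more nucleophilic, fixes the position of the new alkene, needs no hydrogen transfer to oxygen and uses a Lewis acid that cannot chelate. It sets out from 2 and comes back to the route at 24. Acid bromide 2 is esterified with commercial 2-[(trimethylsilyl)methyl]prop-2-en-1-ol (pyridine, CH2Cl2) to 2-[(trimethylsilyl)methyl]prop-2-en-1-yl 2-bromopropanoate F1. PPh3 converts this into the phosphonium bromide F2 and aqueous NaOH into the silyl-substituted ylide F3. Steps 4 to 13 are then repeated unchanged with 7, 19 (through 20) and the same reagents. This gives in turn the silyl-substituted acetal enoate F4, the vinyl ether F5, the Claisen aldehyde F6, the silylmethyl lactone aldehyde F7, the syn-aldol adduct F8, its triethylsilyl ether F9 and the allylsilane aldehyde F10. BF3·OEt2 in CH2Cl2 at −78 °C should then close the same bond under the same tether control and the same preference for equatorial ring substituents, with loss of the trimethylsilyl group, to give 24.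

**Step 20 (esterification with the Z acid).** Z to E isomerisation through reversible conjugate addition of DMAP or through a ketene, or loss of acetate with closure to the butenolide, may occur during activation of 31. The fallback builds the Z alkene on the substrate; it sets out from 28 and comes back at 33. Commercial ethyl 2-[bis(2,2,2-trifluoroethoxy)phosphoryl]propanoate is saponified (LiOH) to 2-[bis(2,2,2-trifluoroethoxy)phosphoryl]propanoic acid F11. This is coupled to 28 (DCC, DMAP, CH2Cl2) to give the phosphonopropanoate ester F12. Still–Gennari olefination of F12 with 2-oxoethyl acetate (KN(SiMe3)2, 18-crown-6, THF, −78 °C) should give 33 with Z selectivity.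

**Step 13 (reductive removal of the auxiliary).** Hydride may also attack the lactone carbonyl, or the aldehyde may be over-reduced. The fallback avoids hydride; it sets out from 22 and comes back at 23. Ethanethiol and K2CO3 in CH2Cl2 displace the thiazolidinethione to give the S-ethyl thioester F13 with recovery of 18. Fukuyama reduction (Et3SiH, Pd/C, acetone, rt) should then give 23 without touching the lactone.

## Further compounds

F1 | step 14 | 2-[(trimethylsilyl)methyl]prop-2-en-1-yl 2-bromopropanoate | CC(Br)C(=O)OCC(=C)C[Si](C)(C)C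
F2 | step 14 | triphenyl[1-oxo-1-({2-[(trimethylsilyl)methyl]prop-2-en-1-yl}oxy)propan-2-yl]phosphonium bromide | CC(C(=O)OCC(=C)C[Si](C)(C)C)[P+](c1ccccc1)(c1ccccc1)c1ccccc1.[Br-]
F3 | step 14 | 2-[(trimethylsilyl)methyl]prop-2-en-1-yl 2-(triphenyl-λ5-phosphanylidene)propanoate | CC(C(=O)OCC(=C)C[Si](C)(C)C)=P(c1ccccc1)(c1ccccc1)c1ccccc1
F4 | step 14 | 2-[(trimethylsilyl)methyl]prop-2-en-1-yl (2E,4R)-4-(1-ethoxyethoxy)-2-methylpent-2-enoate | C[C@@H](OC(C)OCC)/C=C(\C)C(=O)OCC(=C)C[Si](C)(C)C
F5 | step 14 | 2-[(trimethylsilyl)methyl]prop-2-en-1-yl (2E,4R)-4-(ethenyloxy)-2-methylpent-2-enoate | C[C@@H](OC=C)/C=C(\C)C(=O)OCC(=C)C[Si](C)(C)C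
F6 | step 14 | 2-[(trimethylsilyl)methyl]prop-2-en-1-yl (2R,3E)-2-methyl-2-(2-oxoethyl)pent-3-enoate | O=CC[C@](C)(/C=C/C)C(=O)OCC(=C)C[Si](C)(C)C
F7 | step 14 | 2-{(3R)-3-methyl-2-oxo-5-[(trimethylsilyl)methyl]-3,6-dihydro-2H-pyran-3-yl}acetaldehyde | O=C1OCC(C[Si](C)(C)C)=C[C@@]1(C)CC=O
F8 | step 14 | (2R,3S)-1-[(4R)-4-benzyl-2-sulfanylidene-1,3-thiazolidin-3-yl]-3-hydroxy-2-{3-[(4-methoxyphenyl)methoxy]prop-1-en-2-yl}-4-{(3R)-3-methyl-2-oxo-5-[(trimethylsilyl)methyl]-3,6-dihydro-2H-pyran-3-yl}butan-1-one | O=C1OCC(C[Si](C)(C)C)=C[C@@]1(C)C[C@H](O)[C@@H](C(=C)COCc2ccc(OC)cc2)C(=O)N3C(=S)SC[C@H]3Cc4ccccc4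
F9 | step 14 | triethylsilyl ether of F8 | O=C1OCC(C[Si](C)(C)C)=C[C@@]1(C)C[C@H](O[Si](CC)(CC)CC)[C@@H](C(=C)COCc2ccc(OC)cc2)C(=O)N3C(=S)SC[C@H]3Cc4ccccc4
F10 | step 14 | (2R,3S)-2-{3-[(4-methoxyphenyl)methoxy]prop-1-en-2-yl}-4-{(3R)-3-methyl-2-oxo-5-[(trimethylsilyl)methyl]-3,6-dihydro-2H-pyran-3-yl}-3-[(triethylsilyl)oxy]butanal | O=C1OCC(C[Si](C)(C)C)=C[C@@]1(C)C[C@H](O[Si](CC)(CC)CC)[C@@H](C(=C)COCc2ccc(OC)cc2)C=O
F11 | step 20 | 2-[bis(2,2,2-trifluoroethoxy)phosphoryl]propanoic acid | CC(C(=O)O)P(=O)(OCC(F)(F)F)OCC(F)(F)F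
F12 | step 20 | (1R,2R,3S,5S,6S)-1-[(tert-butyldimethylsilyl)oxy]-6-{3-[(tert-butyldimethylsilyl)oxy]prop-1-en-2-yl}-5-ethenyl-2-{3-[(4-methoxyphenyl)methoxy]prop-1-en-2-yl}-5-methylcyclohexan-3-yl 2-[bis(2,2,2-trifluoroethoxy)phosphoryl]propanoate | C=C[C@]1(C)C[C@H](OC(=O)C(C)P(=O)(OCC(F)(F)F)OCC(F)(F)F)[C@@H](C(=C)COCc2ccc(OC)cc2)[C@H](O[Si](C)(C)C(C)(C)C)[C@@H]1C(=C)CO[Si](C)(C)C(C)(C)C
F13 | step 13 | S-ethyl (2R,3S)-4-[(3R)-3,5-dimethyl-2-oxo-3,6-dihydro-2H-pyran-3-yl]-2-{3-[(4-methoxyphenyl)methoxy]prop-1-en-2-yl}-3-[(triethylsilyl)oxy]butanethioate | O=C1OCC(C)=C[C@@]1(C)C[C@H](O[Si](CC)(CC)CC)[C@@H](C(=C)COCc2ccc(OC)cc2)C(=O)SCC
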